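**Retrosynthetic overview**
1. The route rests on ring A of the chromone (C4a, C5, C6, C7, C8, C8a): a resorcinol with oxygen on C5 and C7, the methyl on C6 between them, hydrogen on C8 and fusion to the pyranone ring through C4a–C8a. A vinylketene and a 1-siloxypropyne assemble exactly this array in one operation.
2. Target ⇐ desilylation at the C7 oxygen ⇐ ring A by benzannulation (new bonds C5–C6, C7–C8 and C4a–C5) of 2-(2-diazoacetyl)-6-nonacosyl-4H-pyran-4-one with triisopropyl(prop-1-yn-1-yloxy)silane.
3. Diazoketone ⇐ 6-nonacosyl-4-oxo-4H-pyran-2-carboxylic acid ⇐ 2,4,6-triketo ester ⇐ tritriacontane-2,4-dione and diethyl oxalate; the diketone ⇐ pentane-2,4-dione dianion and 1-bromooctacosane.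
4. Siloxyalkyne ⇐ ethyl acetate by ynolate formation and O-silylation.
5. Ring order: the 4-pyranone ring first (step 4), ring A last (step 7).

Key step: step 7

Remark: the C2 chain is taken as unbranched nonacosyl (29 carbons); the target has no stereocentre, so none has to be set. Chromone numbering is used for ring atoms.

**Step 1**
Reactants: 1 octacosan-1-ol
Product: 2 1-bromooctacosane
Conditions: CBr4, PPh3, CH2Cl2–THF, 0 °C to 35 °C
Reagents that add atoms: carbon tetrabromide, BrC(Br)(Br)Br
Why: Appel bromination, in which bromide displaces the alkoxyphosphonium ion of the primary alcohol by SN2 under neutral conditions, so the unfunctionalised chain is untouched.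

**Step 2**
Reactants: 3 pentane-2,4-dione; 2 1-bromooctacosane
Product: 5 tritriacontane-2,4-dione, via dilithium dianion of pentane-2,4-dione 4 (not isolated)
Conditions: LiN(iPr)2 (2.1 equiv per 3), THF, 0 °C; then 2 (0.7 equiv) in warm THF, 0 °C to 40 °C; 1 M HCl
Reagents that add atoms: none
Why: Hauser–Harris γ-alkylation, in which the β-diketone dianion reacts with the primary bromide by SN2 only at its more basic terminal carbanion, turning the C1 methyl into the first carbon of the nonacosyl chain.

**Step 3**
Reactants: 5 tritriacontane-2,4-dione; 6 diethyl oxalate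
Product: 7 ethyl 2,4,6-trioxopentatriacontanoate
Conditions: NaOEt (2.5 equiv), EtOH–toluene, 60 °C; then cold 1 M HCl
Reagents that add atoms: none
Why: crossed Claisen condensation with non-enolisable diethyl oxalate, which should occur at the unhindered C1 methyl and not at the C5 methylene (as in oxalate condensations of methyl alkyl ketones) and is driven by formation of the stabilised dienolate.

**Step 4**
Reactants: 7 ethyl 2,4,6-trioxopentatriacontanoate
Product: 9 6-nonacosyl-4-oxo-4H-pyran-2-carboxylic acid, via ethyl 6-nonacosyl-4-oxo-4H-pyran-2-carboxylate 8 (not isolated)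
Conditions: conc. HCl, AcOH, 100 °C
Reagents that add atoms: water, O
Why: acid-catalysed cyclodehydration of the 1,3,5-tricarbonyl unit (the C6 enol oxygen adds to the C2 ketone, then water is lost) closes the 4-pyranone as in the chelidonic acid synthesis, and the hot aqueous acid hydrolyses the ester.

**Step 5**
Reactants: 9 6-nonacosyl-4-oxo-4H-pyran-2-carboxylic acid
Product: 11 2-(2-diazoacetyl)-6-nonacosyl-4H-pyran-4-one, via 6-nonacosyl-4-oxo-4H-pyran-2-carbonyl chloride 10 (not isolated)
Conditions: SOCl2, cat. DMF, toluene, 70 °C, evaporate; then 10 added to CH2N2 (3 equiv), Et2O–THF, 0 °C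
Reagents that add atoms: diazomethane, C=[N+]=[N-]
Why: acid chloride formation followed by Arndt–Eistert-type acylation of diazomethane, in which the acid chloride has no α-hydrogen (no ketene pathway) and the excess diazomethane removes HCl so that the diazoketone is not converted into the chloromethyl ketone.

**Step 6**
Reactants: 12 ethyl acetate
Product: 15 triisopropyl(prop-1-yn-1-yloxy)silane, via lithium 1,1-dibromoprop-1-en-2-olate 13 (not isolated), via lithium prop-1-yn-1-olate 14 (not isolated)
Conditions: CH2Br2, lithium 2,2,6,6-tetramethylpiperidide (2.1 equiv), THF, −78 °C; then n-BuLi, −78 °C to 20 °C; then TIPSCl, −78 °C to 20 °C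
Reagents that add atoms: dibromomethane, BrCBr; chlorotriisopropylsilane, CC(C)[Si](Cl)(C(C)C)C(C)C
Why: Kowalski ester homologation, in which LiCHBr2 adds to the ester, bromine–lithium exchange on the dibromo enolate triggers a carbenoid 1,2-shift of the methyl group to the ynolate, and the bulky silyl chloride traps the ynolate on oxygen.

**Step 7**
Reactants: 11 2-(2-diazoacetyl)-6-nonacosyl-4H-pyran-4-one; 15 triisopropyl(prop-1-yn-1-yloxy)silane
Product: 19 5-hydroxy-6-methyl-2-nonacosyl-7-(triisopropylsilyloxy)-4H-chromen-4-one, via pyranonyl ketene 16 (not isolated), via siloxycyclobutenone 17 (not isolated), via dienylketene 18 (not isolated)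
Conditions: 15 (2.5 equiv), degassed ClCH2CH2Cl, hν (365 nm), 25–30 °C; then 80 °C in the dark
Reagents that add atoms: none
Why: Excitation of the diazoketone at 365 nm, away from the pyranone π–π* band near 250 nm, expels N2 and triggers a Wolff rearrangement in which the pyranon-2-yl group migrates to the diazo carbon, giving ketene 16 whose CH carbon becomes C8 and whose carbonyl carbon becomes C5. The polarised ynol ether 15 adds to the ketene by [2+2] cycloaddition to give cyclobutenone 17 (C5–C6 and C7–C8 formed), which on heating undergoes 4π electrocyclic opening to dienylketene 18. Ring A is then closed by thermal disrotatory 6π electrocyclisation of 18 onto pyranone C3, forming C4a–C5, and the cyclohexadienone tautomerises to the C5 phenol, which is hydrogen-bonded to the C4 carbonyl. The closest known reaction is the Danheiser benzannulation in its photochemical Wolff variant, as run with vinyl and heteroaryl diazomethyl ketones and triisopropylsiloxyalkynes. No stereocentre remains in 19, since the one in racemic 17 is lost on ring opening. The step needs the [2+2] regiochemistry, which is secured because the methyl-bearing carbon of the ynol ether is its nucleophilic terminus and bonds to the electrophilic ketene carbonyl carbon (methyl at C6, silyloxy at C7); the closure has only one site open to it, because the other neighbour of pyranone C2 is the ring oxygen.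

**Step 8**
Reactants: 19 5-hydroxy-6-methyl-2-nonacosyl-7-(triisopropylsilyloxy)-4H-chromen-4-one
Product: 20 5,7-dihydroxy-6-methyl-2-nonacosyl-4H-chromen-4-one
Conditions: Bu4NF, AcOH, THF, 0 °C to 20 °C
Reagents that add atoms: none
Why: fluoride-induced cleavage of the aryl silyl ether, driven by the strong Si–F bond, with acetic acid buffering the phenoxide so that the chromone and the chelated C5 hydroxyl are left untouched.

**Compound list**
1 | octacosan-1-ol | CCCCCCCCCCCCCCCCCCCCCCCCCCCCO | starting material
2 | 1-bromooctacosane | CCCCCCCCCCCCCCCCCCCCCCCCCCCCBr | intermediate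
3 | pentane-2,4-dione | CC(=O)CC(C)=O | starting material
4 | dilithium penta-1,3-diene-2,4-diolate (dianion of pentane-2,4-dione) | [Li+].[Li+].C=C([O-])C=C(C)[O-] | intermediate
5 | tritriacontane-2,4-dione | CC(=O)CC(=O)CCCCCCCCCCCCCCCCCCCCCCCCCCCCC | intermediate
6 | diethyl oxalate | CCOC(=O)C(=O)OCC | starting material
7 | ethyl 2,4,6-trioxopentatriacontanoate | CCOC(=O)C(=O)CC(=O)CC(=O)CCCCCCCCCCCCCCCCCCCCCCCCCCCCC | intermediate
8 | ethyl 6-nonacosyl-4-oxo-4H-pyran-2-carboxylate | CCCCCCCCCCCCCCCCCCCCCCCCCCCCCc1cc(=O)cc(C(=O)OCC)o1 | intermediate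
9 | 6-nonacosyl-4-oxo-4H-pyran-2-carboxylic acid | CCCCCCCCCCCCCCCCCCCCCCCCCCCCCc1cc(=O)cc(C(=O)O)o1 | intermediate
10 | 6-nonacosyl-4-oxo-4H-pyran-2-carbonyl chloride | CCCCCCCCCCCCCCCCCCCCCCCCCCCCCc1cc(=O)cc(C(=O)Cl)o1 | intermediate
11 | 2-(2-diazoacetyl)-6-nonacosyl-4H-pyran-4-one | CCCCCCCCCCCCCCCCCCCCCCCCCCCCCc1cc(=O)cc(C(=O)C=[N+]=[N-])o1 | intermediate
12 | ethyl acetate | CCOC(C)=O | starting material
13 | lithium 1,1-dibromoprop-1-en-2-olate | [Li+].CC([O-])=C(Br)Br | intermediate
14 | lithium prop-1-yn-1-olate | [Li+].CC#C[O-] | intermediate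
15 | triisopropyl(prop-1-yn-1-yloxy)silane | CC#CO[Si](C(C)C)(C(C)C)C(C)C | intermediate
16 | 6-nonacosyl-2-(2-oxoethenyl)-4H-pyran-4-one (pyranonyl ketene) | CCCCCCCCCCCCCCCCCCCCCCCCCCCCCc1cc(=O)cc(C=C=O)o1 | intermediate
17 | 2-methyl-4-(6-nonacosyl-4-oxo-4H-pyran-2-yl)-3-(triisopropylsilyloxy)cyclobut-2-en-1-one (racemic) | CCCCCCCCCCCCCCCCCCCCCCCCCCCCCc1cc(=O)cc(C2C(=O)C(C)=C2O[Si](C(C)C)(C(C)C)C(C)C)o1 | intermediate
18 | (3E)-2-methyl-4-(6-nonacosyl-4-oxo-4H-pyran-2-yl)-3-(triisopropylsilyloxy)buta-1,3-dien-1-one (dienylketene) | CCCCCCCCCCCCCCCCCCCCCCCCCCCCCc1cc(=O)cc(/C=C(/O[Si](C(C)C)(C(C)C)C(C)C)C(C)=C=O)o1 | intermediate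
19 | 5-hydroxy-6-methyl-2-nonacosyl-7-(triisopropylsilyloxy)-4H-chromen-4-one | CCCCCCCCCCCCCCCCCCCCCCCCCCCCCc1cc(=O)c2c(O)c(C)c(O[Si](C(C)C)(C(C)C)C(C)C)cc2o1 | intermediate
20 | 5,7-dihydroxy-6-methyl-2-nonacosyl-4H-chromen-4-one | CCCCCCCCCCCCCCCCCCCCCCCCCCCCCc1cc(=O)c2c(O)c(C)c(O)cc2o1 | target

**Step count**
Total steps: 8. Longest linear sequence: 7 steps (steps 1, 2, 3, 4, 5, 7, 8); step 6 is the side branch to the siloxyalkyne.

**Steps most likely to fail**

Step 7. The light may be taken up by the pyranone chromophore (photoisomerisation), the Wolff migration of the electron-poor pyranonyl group may be slow, and the ketene may oligomerise before it meets the alkyne. The fallback makes the same ketene without light. Setting out from 11, a PhCO2Ag/Et3N-catalysed Wolff rearrangement in aqueous THF (Arndt–Eistert homologation) should give (6-nonacosyl-4-oxo-4H-pyran-2-yl)acetic acid F1. F1 is kept cold to avoid decarboxylation and converted with oxalyl chloride and cat. DMF in CH2Cl2 at 0 °C into (6-nonacosyl-4-oxo-4H-pyran-2-yl)acetyl chloride F2. Slow addition of Et3N to F2 and 15 in toluene generates ketene 16 by dehydrochlorination; cycloaddition to 17 and heating at 80–110 °C then carry the sequence through 18 back to 19.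

Step 5. Diazomethane may add as a 1,3-dipole across the acylated C2=C3 bond of the pyranone, HCl may convert the diazoketone into the chloromethyl ketone, and the pyranone oxygen may be chlorinated during acid chloride formation. The fallback avoids both the acid chloride and diazomethane. Setting out from 5, the dianion (LiN(iPr)2, 3 equiv, THF) is acylated on its methyl terminus with ethyl 2,2-diethoxypropanoate (Hauser–Harris triketone synthesis) to give 2,2-diethoxyhexatriacontane-3,5,7-trione F3. Aqueous acid (HCl, AcOH) cyclises F3 and unmasks the ketone to give 2-acetyl-6-nonacosyl-4H-pyran-4-one F4. LiN(SiMe3)2 and 2,2,2-trifluoroethyl trifluoroacetate at −78 °C acylate the acetyl methyl group to give 4,4,4-trifluoro-1-(6-nonacosyl-4-oxo-4H-pyran-2-yl)butane-1,3-dione F5. F5 is treated without isolation with methanesulfonyl azide, Et3N and water in MeCN (detrifluoroacetylative diazo transfer) and so returns to 11.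

Step 3. Acylation may occur on the C5 methylene or on the central C3 carbon, ethoxide may cleave the diketone by retro-Claisen reaction, and poor solubility of the long-chain enolate may stall the condensation. The fallback reverses the order of the two C–C bond formations so that no regiochemical question arises. Setting out from 3 and 6, NaOEt-mediated Claisen condensation of the symmetrical diketone gives ethyl 2,4,6-trioxoheptanoate F6. LiN(iPr)2 (3.1 equiv) in THF converts it into the trilithium trianion of ethyl 2,4,6-trioxoheptanoate F7, which is alkylated by 2 at its terminal, most basic carbanion and returns to 7 after acidic work-up.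

**Further compounds**
F1 | step 7 | (6-nonacosyl-4-oxo-4H-pyran-2-yl)acetic acid | CCCCCCCCCCCCCCCCCCCCCCCCCCCCCc1cc(=O)cc(CC(=O)O)o1
F2 | step 7 | (6-nonacosyl-4-oxo-4H-pyran-2-yl)acetyl chloride | CCCCCCCCCCCCCCCCCCCCCCCCCCCCCc1cc(=O)cc(CC(=O)Cl)o1
F3 | step 5 | 2,2-diethoxyhexatriacontane-3,5,7-trione | CCOC(C)(OCC)C(=O)CC(=O)CC(=O)CCCCCCCCCCCCCCCCCCCCCCCCCCCCC
F4 | step 5 | 2-acetyl-6-nonacosyl-4H-pyran-4-one | CCCCCCCCCCCCCCCCCCCCCCCCCCCCCc1cc(=O)cc(C(C)=O)o1
F5 | step 5 | 4,4,4-trifluoro-1-(6-nonacosyl-4-oxo-4H-pyran-2-yl)butane-1,3-dione | CCCCCCCCCCCCCCCCCCCCCCCCCCCCCc1cc(=O)cc(C(=O)CC(=O)C(F)(F)F)o1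
F6 | step 3 | ethyl 2,4,6-trioxoheptanoate | CCOC(=O)C(=O)CC(=O)CC(C)=O
F7 | step 3 | trilithium trianion of ethyl 2,4,6-trioxoheptanoate | [Li+].[Li+].[Li+].CCOC(=O)C([O-])=CC([O-])=CC([O-])=C
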